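**Retrosynthetic overview**

1. Rings: germacrone 1 already holds the ten-membered carbocycle of the germacrane-to-eudesmane biogenesis. One catalyst-controlled, proton-initiated transannular C5–C10 closure forms both six-membered rings at once (exocyclic isomer 2 drains to dienone 3) and sets C5 and C10.
2. C3/C4 oxygens: α-face ketohydroxylation of the 3,4-alkene of 3 gives ketol 4, and hydroxyl-directed reduction gives trans-diol 5.
3. Ester: 5 plus angelic acid 6, through mixed anhydride 7, gives angelate 8.
4. Last disconnection: the C11–OOH and 6,7-alkene of target 9 come from the 7(11)-en-8-one 8 by a singlet-oxygen ene reaction, the presumed last biogenetic event.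

Assumption: the SMILES is read as the (3S,4S,5R,10R)-eudesmane (3β-angeloyloxy, 4α-OH, 4β-Me, 5α-H, 10β-Me; eudesmane/germacrane numbering throughout), and the chiral acid in step 1 is whichever antipode is found to deliver (5R,10R)-3.

**Route**

Step 1
Reactants: 1 germacrone
Product: 3 (5R,10R)-eudesma-3,7(11)-dien-8-one, via exocyclic 4(15)-ene isomer 2 (not isolated)
Conditions: chiral IDPi acid HN[P(=NSO2CF3)(O2C20H10Ar2)]2, Ar = 3,5-(CF3)2C6H3, from BINOL, C74H33F30N3O8P2S2 (5 mol %, enantiomer as required for (5R,10R)-3), (CF3)3COH/CH2Cl2 1:4, −40 → −20 °C, until 2 is consumed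
Reagents that add atoms: none
Why: Proposed new method: the confined chiral acid protonates C1 of the 1(10)-alkene of one of the two rapidly interconverting planar-chiral crossed conformers of 1 inside its pocket while the 4,5-alkene attacks C10 across the ring (anti addition to two E-alkenes, so the trans ring fusion with 5α-H and 10β-Me is set in one event and its absolute sense by the chiral ion pair), the C4 cation then loses H3 to the counter-anion and any exocyclic isomer 2 is reprotonated to the same cation until it drains to the trisubstituted alkene 3; the closest known reaction types are the racemic acid-catalysed transannular cyclisation of germacrone to selinadienones and IDPi-catalysed enantioselective proton-initiated polyene cyclisation in fluorinated alcohols.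

Step 2
Reactants: 3 (5R,10R)-eudesma-3,7(11)-dien-8-one
Product: 4 (4S,5R,10R)-4-hydroxyeudesm-7(11)-ene-3,8-dione
Conditions: RuCl3·3H2O (1 mol %), 2KHSO5·KHSO4·K2SO4, NaHCO3, EtOAc/MeCN/H2O 6:6:1, 0 °C → rt, 30 min
Reagents that add atoms: potassium peroxymonosulfate, [K+].[O-]S(=O)(=O)OO
Why: Plietker-type RuO4-catalysed ketohydroxylation, in which RuO4 adds [3+2] to the electron-rich trisubstituted 3,4-alkene from the α-face (the β-face is blocked by the axial C10 methyl and the tetrasubstituted enone alkene is electron-poor), which sets C4 as 4α-OH/4β-Me, and peroxymonosulfate then oxidises the ruthenate ester at the secondary carbon to the C3 ketone.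

Step 3
Reactants: 4 (4S,5R,10R)-4-hydroxyeudesm-7(11)-ene-3,8-dione
Product: 5 (3S,4S,5R,10R)-3,4-dihydroxyeudesm-7(11)-en-8-one
Conditions: Me4NBH(OAc)3, MeCN/AcOH 1:1, −20 → 0 °C
Reagents that add atoms: none
Why: Saksena–Evans hydroxyl-directed reduction, in which the 4α-OH exchanges onto boron and delivers hydride intramolecularly to the α (axial) face of C3, giving the equatorial 3β-OH trans to the 4α-OH, while the reagent leaves the hindered, non-hydroxylated C8 enone untouched.

Step 4
Reactants: 5 (3S,4S,5R,10R)-3,4-dihydroxyeudesm-7(11)-en-8-one; 6 angelic acid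
Product: 8 (3S,4S,5R,10R)-3-angeloyloxy-4-hydroxyeudesm-7(11)-en-8-one, via angelic 2,4,6-trichlorobenzoic anhydride 7 (not isolated)
Conditions: 6, 2,4,6-Cl3C6H2COCl, Et3N, toluene, 23 °C, 2 h; then 5, 80 °C
Reagents that add atoms: angelic acid, C/C=C(/C)C(=O)O
Why: Yamaguchi-type mixed-anhydride esterification run without a nucleophilic catalyst, which acylates only the secondary 3β-OH (the tertiary 4α-OH is inert) and keeps the Z geometry of the angelate, with no stereocentre touched.

Step 5
Reactants: 8 (3S,4S,5R,10R)-3-angeloyloxy-4-hydroxyeudesm-7(11)-en-8-one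
Product: 9 (3S,4S,5R,10R)-3-angeloyloxy-4-hydroxy-11-hydroperoxyeudesm-6-en-8-one
Conditions: O2 (1 atm), 5,10,15,20-tetraphenylporphyrin (1 mol %), white LED, CH2Cl2, 0 °C, stopped at full conversion of 8
Reagents that add atoms: dioxygen, O=O
Why: Schenck ene reaction of singlet oxygen with the s-cis-locked tetrasubstituted enone, in which the gem effect directs abstraction of the axial 6β-H (the CH2 geminal to the carbonyl on C7) so that oxygen is delivered to C11 and the alkene moves to C6=C7; C11 is not stereogenic, and the less electron-rich trisubstituted angelate alkene reacts much more slowly.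

**Compound list**

1 | germacrone, (3E,7E)-3,7-dimethyl-10-(propan-2-ylidene)cyclodeca-3,7-dien-1-one | C/C1=C\CC/C(C)=C/CC(=C(C)C)C(=O)C1 | starting material
2 | (5S,10R)-eudesma-4(15),7(11)-dien-8-one (5α-H, 10β-Me, exocyclic alkene) | C=C1CCC[C@]2(C)CC(=O)C(=C(C)C)C[C@@H]12 | intermediate
3 | (5R,10R)-eudesma-3,7(11)-dien-8-one (5α-H, 10β-Me) | CC1=CCC[C@]2(C)CC(=O)C(=C(C)C)C[C@@H]12 | intermediate
4 | (4S,5R,10R)-4-hydroxyeudesm-7(11)-ene-3,8-dione (4α-OH, 4β-Me) | O=C1CC[C@]2(C)CC(=O)C(=C(C)C)C[C@H]2[C@]1(C)O | intermediate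
5 | (3S,4S,5R,10R)-3,4-dihydroxyeudesm-7(11)-en-8-one (3β,4α-diol) | O[C@H]1CC[C@]2(C)CC(=O)C(=C(C)C)C[C@H]2[C@]1(C)O | intermediate
6 | angelic acid, (Z)-2-methylbut-2-enoic acid | C/C=C(/C)C(=O)O | starting material
7 | angelic 2,4,6-trichlorobenzoic anhydride | C/C=C(/C)C(=O)OC(=O)c1c(Cl)cc(Cl)cc1Cl | intermediate
8 | (3S,4S,5R,10R)-3-angeloyloxy-4-hydroxyeudesm-7(11)-en-8-one | C/C=C(/C)C(=O)O[C@H]1CC[C@]2(C)CC(=O)C(=C(C)C)C[C@H]2[C@]1(C)O | intermediate
9 | (3S,4S,5R,10R)-3-angeloyloxy-4-hydroxy-11-hydroperoxyeudesm-6-en-8-one (CNP0161122.1) | C/C=C(/C)C(=O)O[C@H]1CC[C@]2(C)CC(=O)C(C(C)(C)OO)=C[C@H]2[C@]1(C)O | target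

**Totals**

Total step count: 5. Longest linear sequence: 5 steps (from germacrone 1).

**Steps most likely to fail, with fallbacks**

Step 1 (enantiocontrol and Δ3 regiocontrol of the proton-initiated closure). The fallback sets out from 1 and carries the absolute information in an epoxide instead of in the catalyst's proton. Shi epoxidation of the 1(10)-alkene (D-fructose-derived Shi ketone, 2KHSO5·KHSO4·K2SO4, K2CO3, MeCN/dimethoxymethane/H2O, 0 °C; the 4,5-regioisomer is separated) gives (1R,10R)-1,10-epoxygermacra-4E,7(11)-dien-8-one F1. BF3·OEt2 (CH2Cl2, −78 °C) opens the epoxide at C10 while the 4,5-alkene closes the C5–C10 bond, giving 1β-hydroxy-5α-eudesma-3,7(11)-dien-8-one F2. The extra hydroxyl is removed by Barton–McCombie deoxygenation: thiocarbonyldiimidazole gives 1β-(imidazol-1-ylthiocarbonyloxy)-5α-eudesma-3,7(11)-dien-8-one F3, and Bu3SnH/AIBN (toluene, 90 °C) comes back to the route at 3.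

Step 2 (chemoselectivity and over-oxidation in the one-step ketohydroxylation). The fallback sets out from 3 and splits the oxidation in two. Catalytic K2OsO4·2H2O with N-methylmorpholine N-oxide (acetone/H2O) dihydroxylates the 3,4-alkene from the α-face to give 3α,4α-dihydroxy-5α-eudesm-7(11)-en-8-one F4. Selective oxidation of its secondary hydroxyl (SO3·pyridine, DMSO, iPr2NEt, 0 °C) comes back to the route at 4.

Step 4 (acylation of a hindered alcohol and Z-to-E drift to the tiglate). The fallback sets out from 5 and builds the angelate alkene on the molecule instead of transferring it. DCC with catalytic DMAP and 2-[bis(2,2,2-trifluoroethoxy)phosphoryl]propanoic acid esterify the 3β-OH to give 3β-{2-[bis(2,2,2-trifluoroethoxy)phosphoryl]propanoyloxy}-4α-hydroxy-5α-eudesm-7(11)-en-8-one F5. Z-selective Still–Gennari olefination with acetaldehyde (KN(SiMe3)2, 1.05 equiv, 18-crown-6, THF, −78 °C; the phosphonate C–H is by far the most acidic site) comes back to the route at 8.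

**Further compounds**

F1 | step 1 | (1R,10R)-1,10-epoxygermacra-4E,7(11)-dien-8-one | C[C@@]12CC(=O)C(=C(C)C)C/C=C(C)/CC[C@H]1O2
F2 | step 1 | 1β-hydroxy-5α-eudesma-3,7(11)-dien-8-one | CC1=CC[C@@H](O)[C@]2(C)CC(=O)C(=C(C)C)C[C@@H]12
F3 | step 1 | 1β-(imidazol-1-ylthiocarbonyloxy)-5α-eudesma-3,7(11)-dien-8-one | CC1=CC[C@@H](OC(=S)n3ccnc3)[C@]2(C)CC(=O)C(=C(C)C)C[C@@H]12
F4 | step 2 | 3α,4α-dihydroxy-5α-eudesm-7(11)-en-8-one | O[C@@H]1CC[C@]2(C)CC(=O)C(=C(C)C)C[C@H]2[C@]1(C)O
F5 | step 4 | 3β-{2-[bis(2,2,2-trifluoroethoxy)phosphoryl]propanoyloxy}-4α-hydroxy-5α-eudesm-7(11)-en-8-one (both epimers at the phosphonate carbon) | CC(C(=O)O[C@H]1CC[C@]2(C)CC(=O)C(=C(C)C)C[C@H]2[C@]1(C)O)P(=O)(OCC(F)(F)F)OCC(F)(F)F
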